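# Proposed synthesis of 2,3,7-tribromo-1H-indole

## Structural features

The target is a 1H-indole in which a benzene ring (C3a, C4 to C7, C7a) shares the C3a–C7a bond with a pyrrole ring (N1, C2, C3), and it carries bromine on C2, C3 and C7 beside a free N–H. There is no stereocenter, so the problem is one of regiochemistry and functional-group tolerance. The two pyrrole bromines sit on the electron-rich enamine part of the ring and make the free N–H compound sensitive to acid, light, oxidants and water, so they are best introduced last and under neutral conditions. The C7 bromine is the real difficulty, because electrophilic bromination of an indole goes to C3, then C2, then the C5/C6 region, and not cleanly to C7. This bromine must therefore arrive with the starting arene and survive every later step, which speaks against low-valent metals and organolithium reagents. C7 is ortho to C7a, which bears N1, and C3a on the other side of C7a bears C3, so a benzene with bromine, nitrogen and a one-carbon electrophile on three neighbouring carbons holds the whole substitution pattern. The key step exploits this: the nitrogen of such an arene is extended by a glycinate arm (future C2), and the C2–C3 bond is closed by aldol condensation onto the formyl carbon (future C3). The ester that acidifies the C2 hydrogens stays on C2 and marks the position where bromine later replaces carbon.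

## Logic of the disconnections

**11 to 9.** The C3–Br and C2–Br bonds of 11 are cut first. C3–Br goes back to C3–H and C2–Br to a C2–CO2H group, which leads to 9 by way of 10. This keeps the two labile pyrrole bromines out of all earlier steps and leaves a robust acid as the last isolated intermediate. The forward step needs an electrophilic bromine source that reacts twice on the pyrrole ring only. The second attack must occur at the carboxyl-bearing carbon with loss of CO2, under neutral, dry conditions that leave the benzene ring alone.

**9 to 7.** The N1–H and CO2H groups of 9 are traced back to the N1–sulfonyl and CO2Et groups of 7, cutting an N–S bond and an acyl–O bond, by way of 8. Both groups are needed by the ring construction and both fall to hydroxide, so one operation removes them together. The forward step must cleave both completely without touching C7–Br.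

**7 to 5.** The C2–C3 bond of the pyrrole ring of 7 is cut, read as the retron of an aldol condensation, by way of 6. This opens the five-membered ring to the acyclic 5, in which every ring atom and the C7 bromine are already in place. The forward step needs enolate formation at the glycinate CH2 and loss of water, not loss of the sulfonyl group, from the aldol adduct.

**5 to 3 and 4.** The N–CH2 bond of 5 is cut. The acidic sulfonamide N–H of 3 allows alkylation with 4 using a mild carbonate base. The simplification is a two-carbon electrophile split off from a simple sulfonanilide. The forward step needs a base mild enough not to start the aldol closure prematurely and a nitrogen anion that alkylates despite two ortho substituents.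

**3 to 1 and 2.** The N–S bond of 3 is cut, which leaves 1 and 2, both commercial. The forward step must sulfonylate a hindered, deactivated aniline once, without self-condensation of the amino aldehyde.

## Other disconnections considered

Alternative 1: The benzene ring is cut at C7–C7a and C3a–C4 and built onto a preformed five-membered nitrogen ring.
- **Forward key step:** 3-bromo-2H-pyran-2-one A1 and tert-butyl 2,3-dihydro-1H-pyrrole-1-carboxylate A2 undergo an inverse-demand Diels–Alder reaction. The nucleophilic β-carbon of A2 bonds to C6 of A1 and its nitrogen-bearing carbon to the bromine-bearing C3. The bridged lactone loses CO2, and a quinone oxidant in the same flask dehydrogenates the 3a,7a-dihydroarene to tert-butyl 7-bromoindoline-1-carboxylate A3.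
- **In favour:** the polarity of the two partners places bromine at C7. The route is convergent and needs no hindered aniline and no aldehyde.
- **Against:** cycloaddition and CO2 loss need prolonged heating. The dihydroarene has a second way to aromatise, expulsion of the carbamate nitrogen from C7a together with the C3a hydrogen. This would open the five-membered ring to tert-butyl N-[2-(3-bromophenyl)ethyl]carbamate A4. A3 is at the indoline oxidation level and has no handle at C2 or C3, so carbamate removal, dehydrogenation and two C–H brominations would still follow.
- **Comparison:**
  - Structure: this plan builds the ring that carries one substituent, while the chosen plan builds the ring that carries two and marks C2 in advance.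
  - Mechanism: the regiochemistry is as dependable as in the chosen aldol (equal). Both plans face a question of which group leaves on aromatisation (equal). The pericyclic cascade is harsher than carbonate at 70 °C.
  - Step economy: A3 is reached in one step from two simple partners, against three steps to 7. This is better before the key step and about equal overall, at four to five steps.

Alternative 2: Both rings are cut at once, at C3a–C7a, C4–C5 and C6–C7.
- **Forward key step:** N-(bromoethynyl)-N-(but-3-yn-1-yl)-4-methylbenzenesulfonamide A5 and acetylene A6 are cyclotrimerised with Cp*RuCl(cod) to 7-bromo-1-tosylindoline A7.
- **In favour:** three C–C bonds and two rings form in one step, a higher bond-forming density than the chosen aldol (better). The bromine position is fixed by the bromoynamide unit of A5 (equal in regiochemical certainty).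
- **Against:** A5 is a sensitive bromoynamide that itself needs several steps. Its alkynyl C–Br bond can add oxidatively to the divalent ruthenium centre. A6 is a gas that brings a handling hazard and can trimerise with itself. A7, like A3, has no C2/C3 functionality, so dehydrogenation, sulfonyl removal and dibromination would follow.
- **Comparison:**
  - Structure: a de novo benzene synthesis is spent on a ring with one substituent.
  - Mechanism: this is metallacycle chemistry next to a C–Br bond, against metal-free enolate chemistry in the chosen plan.
  - Step economy: roughly seven to eight steps, against five.

Alternative 3: The cut is at N1–C2 and C3–Br.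
- **Forward key step:** an N-bromoimide activates the bromoalkyne of N-[2-bromo-6-(bromoethynyl)phenyl]-4-methylbenzenesulfonamide A8. The sulfonamide nitrogen attacks the bromine-bearing alkyne carbon in a 5-endo-dig closure while the new bromine goes to the inner carbon. The product is 2,3,7-tribromo-1-tosylindole A9, and only sulfonyl removal would remain.
- **In favour:** all three bromines are in place at ring closure. The end game is one step, and the dibromoindole stays N-protected until the end. On both points this plan is better than the chosen one, which needs a halodecarboxylation.
- **Against:** bromonium transfer to an electron-poor 1-bromoalkyne is less assured than to an ordinary aryl alkyne. Simple addition across the triple bond or N-bromination could compete with ring closure. A8 requires a Sonogashira coupling that must tell two halogens on one arene apart. The final desulfonylation of A9 must spare a C2–Br bond on an electron-poor ring.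
- **Comparison:**
  - Structure: this is the most target-oriented plan.
  - Mechanism: the chosen aldol has closer precedent for its substrate class.
  - Step economy: about equal overall, at five to six steps, and better after the key step.

Key step: step 3

## Route

Remark (atom mapping): the formyl carbon of 1 becomes C3, its nitrogen N1, its bromine-bearing carbon C7, and the CH2 of 4 becomes C2; the structures of 5 and 7 are consistent with this mapping, and tosyl and ethyl ester are chosen because the sulfonyl group makes N–H alkylation possible with carbonate and both groups fall to hydroxide in one step.

Remark (assumption): in step 4 the N–S bond is taken to break before the ester is saponified; the opposite order would give the same product 9.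

Step 1
Reactants: 1 2-amino-3-bromobenzaldehyde; 2 p-toluenesulfonyl chloride
Product: 3 N-(2-bromo-6-formylphenyl)-4-methylbenzenesulfonamide
Conditions: pyridine, DMAP (cat.), 50 °C
Reagents that add atoms: none
Why: N-sulfonylation of an aniline in pyridine, which traps HCl and suppresses acid-catalysed self-condensation of the amino aldehyde. Gentle heating and DMAP compensate for the two ortho substituents, and the acidic mono-sulfonamide resists a second sulfonylation.

Step 2
Reactants: 3 N-(2-bromo-6-formylphenyl)-4-methylbenzenesulfonamide; 4 ethyl bromoacetate
Product: 5 ethyl N-(2-bromo-6-formylphenyl)-N-tosylglycinate
Conditions: K2CO3 (1.5 equiv), MeCN, 25 °C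
Reagents that add atoms: none
Why: SN2 N-alkylation of the sulfonamide anion with a reactive α-halo ester. Carbonate in acetonitrile at room temperature deprotonates N–H but hardly enolises the glycinate, so 5 can be isolated, and any material that has already cyclised is simply carried into step 3.

Step 3
Reactants: 5 ethyl N-(2-bromo-6-formylphenyl)-N-tosylglycinate
Product: 7 ethyl 7-bromo-1-tosylindole-2-carboxylate, via 3-hydroxyindoline aldol adduct 6 (not isolated)
Conditions: K2CO3 (2 equiv), DMF, 70 °C
Reagents that add atoms: none
Why: Carbonate deprotonates the glycinate CH2, which is acidified by the ester and the N-sulfonyl group, and the enolate adds to the ortho formyl carbon to form C2–C3 and give 6. The pyrrole ring closes in a 5-exo-trig mode with the enolate double bond exocyclic to the new ring. A second deprotonation at C2 expels hydroxide from C3 by E1cB elimination, and the gain of the aromatic pyrrole ring drives this. The closest known reaction type is the base-mediated cyclisation of N-sulfonyl-N-(2-acylaryl)glycinates to 1-sulfonylindole-2-carboxylates, an intramolecular aldol condensation. The two stereocenters of 6 (C2 and C3, racemic mixture of diastereomers) are both erased on dehydration, and E1cB elimination needs no particular relative configuration, so nothing has to be controlled. The selectivity needed is loss of hydroxide from C3 and not loss of p-toluenesulfinate from N1 at the same enolate; a weak carbonate base keeps the enolate concentration low, and only C3–O cleavage leads to an aromatic product. Regiochemistry is fixed by the ortho relation of nitrogen and formyl group, and no metal is present that could touch C7–Br. Any N–S cleavage after aromatisation gives 8, which step 4 forms anyway.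

Step 4
Reactants: 7 ethyl 7-bromo-1-tosylindole-2-carboxylate
Product: 9 7-bromo-1H-indole-2-carboxylic acid, via ethyl 7-bromo-1H-indole-2-carboxylate 8 (not isolated)
Conditions: KOH (6 equiv), EtOH/H2O 3:1, 80 °C; then aq. HCl to pH 2
Reagents that add atoms: potassium hydroxide, [K+].[OH-]
Why: Hydroxide attacks the sulfonyl sulfur and releases the ester-stabilised indolide; the strain between the sulfonyl group and the C7 bromine helps this. Saponification of the ethyl ester follows. The unactivated aryl bromide is inert to aqueous base at this temperature.

Step 5
Reactants: 9 7-bromo-1H-indole-2-carboxylic acid
Product: 11 2,3,7-tribromo-1H-indole, via 3,7-dibromo-1H-indole-2-carboxylic acid 10 (not isolated)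
Conditions: NBS (2.05 equiv), LiOAc (10 mol %), DMF, 0 → 25 °C, dark
Reagents that add atoms: N-bromosuccinimide, O=C1CCC(=O)N1Br
Why: The first equivalent brominates C3, the most nucleophilic position, to give 10. The second attacks the C2=C3 enamine unit again, and the ring re-aromatises by loss of CO2 from C2 with bromine ending on C2, an ipso halodecarboxylation of an indole-2-carboxylic acid. The only by-products are succinimide and CO2, so the acid-sensitive product is not exposed to HBr, and the stoichiometry keeps the benzene ring untouched.

## Compound list

1 | 2-amino-3-bromobenzaldehyde | Nc1c(Br)cccc1C=O | starting material
2 | p-toluenesulfonyl chloride | Cc1ccc(cc1)S(Cl)(=O)=O | starting material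
3 | N-(2-bromo-6-formylphenyl)-4-methylbenzenesulfonamide | Cc1ccc(cc1)S(=O)(=O)Nc1c(Br)cccc1C=O | intermediate
4 | ethyl bromoacetate | CCOC(=O)CBr | starting material
5 | ethyl N-(2-bromo-6-formylphenyl)-N-tosylglycinate | CCOC(=O)CN(c1c(Br)cccc1C=O)S(=O)(=O)c1ccc(C)cc1 | intermediate
6 | ethyl 7-bromo-3-hydroxy-1-tosylindoline-2-carboxylate (racemic, mixture of C2/C3 diastereomers; not isolated) | CCOC(=O)C1C(O)c2cccc(Br)c2N1S(=O)(=O)c1ccc(C)cc1 | intermediate
7 | ethyl 7-bromo-1-tosylindole-2-carboxylate | CCOC(=O)c1cc2cccc(Br)c2n1S(=O)(=O)c1ccc(C)cc1 | intermediate
8 | ethyl 7-bromo-1H-indole-2-carboxylate (not isolated) | CCOC(=O)c1cc2cccc(Br)c2[nH]1 | intermediate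
9 | 7-bromo-1H-indole-2-carboxylic acid | OC(=O)c1cc2cccc(Br)c2[nH]1 | intermediate
10 | 3,7-dibromo-1H-indole-2-carboxylic acid (not isolated) | OC(=O)c1[nH]c2c(Br)cccc2c1Br | intermediate
11 | 2,3,7-tribromo-1H-indole | Brc1[nH]c2c(Br)cccc2c1Br | target

## Step count and risks

Total step count: 5. Longest linear sequence: 5 steps (1 → 3 → 5 → 7 → 9 → 11).

**Step 3 (key step).** The most likely failure is fragmentation at nitrogen. The C2 enolate of the aldol adduct can expel p-toluenesulfinate where hydroxide should leave, helped by relief of strain between the sulfonyl group and the C7 bromine. The reaction can also stall at the aldol stage because hydroxide is a poor leaving group. The fallback sets out from 5. The aldol addition is run alone under mild conditions (K2CO3, MeCN, 0 to 25 °C) and 6 is isolated. Its hydroxyl group is converted with MsCl and Et3N in CH2Cl2 at 0 °C into ethyl 7-bromo-3-(methylsulfonyloxy)-1-tosylindoline-2-carboxylate F1. The sulfonate on C3 leaves far more readily than sulfinate from nitrogen, so elimination with the same amine, or with DBU, gives 7, where the route is rejoined.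

**Step 5.** The second bromination may not take the ipso course. Attack at C3 of 10 can end in over-oxidation and hydrolysis towards oxindole-type material if traces of water are present, or bromination can move to the benzene ring before CO2 is lost. The free dibromoindole can also degrade on acidic silica or in light. The fallback sets out from 9. Protodecarboxylation (Ag2CO3 10 mol %, AcOH, DMSO, 120 °C) gives 7-bromo-1H-indole F2. Two equivalents of NBS in THF at −78 → 0 °C then brominate C3, giving 3,7-dibromo-1H-indole F3 without isolation, and then C2 by ordinary C–H substitution. The route is rejoined at 11.

**Step 1.** Sulfonylation may remain incomplete, because the nitrogen lies between two ortho substituents and its lone pair is conjugated with, and hydrogen-bonded to, the formyl group. Forcing conditions invite double sulfonylation or self-condensation of the amino aldehyde. The fallback sets out from 1. NaBH4 in MeOH reduces the aldehyde to (2-amino-3-bromophenyl)methanol F4, whose nitrogen is no longer deactivated. Reagent 2 in pyridine/CH2Cl2 at 0 °C sulfonylates nitrogen in preference to oxygen, giving N-[2-bromo-6-(hydroxymethyl)phenyl]-4-methylbenzenesulfonamide F5. MnO2 in CH2Cl2 oxidises the benzylic alcohol back to the aldehyde, and the route is rejoined at 3.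

**Step 4.** N–S cleavage may be incomplete. If the ester is saponified first, the neighbouring carboxylate repels hydroxide and makes the indolide a poorer leaving group, so an N-sulfonyl acid may persist. The fallback sets out from 7. Tetrabutylammonium fluoride (Bu4NF) in THF at reflux removes the sulfonyl group by fluoride attack at sulfur and gives 8, here isolated. LiOH in THF/H2O at 25 °C then saponifies it, and the route is rejoined at 9.

## Further compounds

F1 | step 3 | ethyl 7-bromo-3-(methylsulfonyloxy)-1-tosylindoline-2-carboxylate | CCOC(=O)C1C(OS(C)(=O)=O)c2cccc(Br)c2N1S(=O)(=O)c1ccc(C)cc1
F2 | step 5 | 7-bromo-1H-indole | Brc1cccc2cc[nH]c12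
F3 | step 5 | 3,7-dibromo-1H-indole | Brc1c[nH]c2c(Br)cccc12
F4 | step 1 | (2-amino-3-bromophenyl)methanol | Nc1c(Br)cccc1CO
F5 | step 1 | N-[2-bromo-6-(hydroxymethyl)phenyl]-4-methylbenzenesulfonamide | Cc1ccc(cc1)S(=O)(=O)Nc1c(Br)cccc1CO
F0 | step 4 | none | none
A1 | alternative 1 | 3-bromo-2H-pyran-2-one | O=C1OC=CC=C1Br
A2 | alternative 1 | tert-butyl 2,3-dihydro-1H-pyrrole-1-carboxylate | CC(C)(C)OC(=O)N1CCC=C1
A3 | alternative 1 | tert-butyl 7-bromoindoline-1-carboxylate | CC(C)(C)OC(=O)N1CCc2cccc(Br)c21
A4 | alternative 1 | tert-butyl N-[2-(3-bromophenyl)ethyl]carbamate | CC(C)(C)OC(=O)NCCc1cccc(Br)c1
A5 | alternative 2 | N-(bromoethynyl)-N-(but-3-yn-1-yl)-4-methylbenzenesulfonamide | Cc1ccc(cc1)S(=O)(=O)N(CCC#C)C#CBr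
A6 | alternative 2 | acetylene | C#C
A7 | alternative 2 | 7-bromo-1-tosylindoline | Cc1ccc(cc1)S(=O)(=O)N1CCc2cccc(Br)c21
A8 | alternative 3 | N-[2-bromo-6-(bromoethynyl)phenyl]-4-methylbenzenesulfonamide | Cc1ccc(cc1)S(=O)(=O)Nc1c(Br)cccc1C#CBr
A9 | alternative 3 | 2,3,7-tribromo-1-tosylindole | Cc1ccc(cc1)S(=O)(=O)n1c(Br)c(Br)c2cccc(Br)c21
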